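**Plan**

1. Retrosynthesis: the five O-benzyl groups are cut first. Ring C of the flavanone unit (O1–C2–C3–C4–C4a–C8a) is then contracted by re-forming a C2–C4 bond, which gives a cyclopropanol fused to a benzofuran (five-membered ring O1–C2–C4–C4a–C8a). Removing C3 as CH2 leaves a 2-aryl-3-silyloxybenzofuran, which is cut at C2–C1′ (enolate arylation), then at the biaryl bond C3′–C8″ (Suzuki–Miyaura); the flavone is cut at O1″–C2″ and Cα–Cβ (chalcone).
2. Forward order: flavone ring (aldol condensation, oxidative cyclisation) → biaryl → benzofuran-3-ol silyl ether → cyclopropane → ring expansion 5→6 to the flavanone → debenzylation.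
3. Enabling feature: C2 of the flavanone is benzylic, bears O1 and lies β to the C4 aryl ketone (a homoenolate carbon). The C2–C4 bond can therefore be put in as the fusion bond of a cyclopropanol and cleaved again by base. The silyl group and the three-membered ring are the temporary helpers, and both are consumed in the key step.
4. Stereochemistry: the only stereocentre (C2, S) comes from enantioselective CH2 transfer to the benzofuran C2=C3 bond, giving the (1aR,6bR)-cyclopropane, and is passed to C2 with inversion in the ring opening. Only a neutral hydrogenolysis follows.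

Key step: step 8

Assumption: the facial sense of the dipeptide-ligated zinc carbenoid on 11 is not established, so the ligand antipode that delivers (1aR,6bR)-12 is used; ring opening in methanol is taken to be invertive, as for 2-arylcyclopropanols (if it proves retentive, the other ligand antipode is used in step 7).

Notation: Ar* = 4-(benzyloxy)-3-[5,7-bis(benzyloxy)-2-(4-methoxyphenyl)-4-oxo-4H-chromen-8-yl]phenyl; Bn = benzyl.

**Route**

Step 1
Reactants: 1 1-[2,4-bis(benzyloxy)-6-hydroxyphenyl]ethan-1-one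
Product: 2 1-[4,6-bis(benzyloxy)-2-hydroxy-3-iodophenyl]ethan-1-one
Conditions: N-iodosuccinimide (1.0 equiv), TsOH·H2O (cat.), MeCN, 0 °C to rt
Reagents that add atoms: N-iodosuccinimide, O=C1CCC(=O)N1I
Why: Electrophilic aromatic iodination should occur ortho to the free, chelated phenol (C3, between OH and OBn), the usual halogenation site of 2-hydroxy-4,6-dialkoxyacetophenones, and one equivalent of reagent limits di-iodination.

Step 2
Reactants: 2 1-[4,6-bis(benzyloxy)-2-hydroxy-3-iodophenyl]ethan-1-one; 3 4-methoxybenzaldehyde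
Product: 4 (E)-1-[4,6-bis(benzyloxy)-2-hydroxy-3-iodophenyl]-3-(4-methoxyphenyl)prop-2-en-1-one
Conditions: KOH, EtOH, rt
Reagents that add atoms: none
Why: Claisen–Schmidt condensation of a methyl ketone with a non-enolisable aldehyde should give the E-chalcone, and the aryl iodide and benzyl ethers are inert to ethanolic hydroxide at room temperature.

Step 3
Reactants: 4 (E)-1-[4,6-bis(benzyloxy)-2-hydroxy-3-iodophenyl]-3-(4-methoxyphenyl)prop-2-en-1-one
Product: 5 5,7-bis(benzyloxy)-8-iodo-2-(4-methoxyphenyl)-4H-chromen-4-one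
Conditions: I2 (10 mol %), DMSO, 120 °C
Reagents that add atoms: none
Why: Iodine-catalysed oxidative cyclisation of a 2′-hydroxychalcone (oxa-Michael addition, α-iodination, elimination, with DMSO as terminal oxidant) should give the flavone, the iodine ortho to the cyclising phenol ending at C8.

Step 4
Reactants: 5 5,7-bis(benzyloxy)-8-iodo-2-(4-methoxyphenyl)-4H-chromen-4-one; 6 [2-(benzyloxy)-5-chlorophenyl]boronic acid
Product: 7 5,7-bis(benzyloxy)-8-[2-(benzyloxy)-5-chlorophenyl]-2-(4-methoxyphenyl)-4H-chromen-4-one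
Conditions: Pd(PPh3)4 (5 mol %), K2CO3, DMF/H2O (9:1), 90 °C
Reagents that add atoms: none
Why: Suzuki–Miyaura coupling at the C8–I bond should form the tri-ortho-substituted biaryl, as in couplings of 8-iodoflavones with ortho-alkoxyarylboron reagents, and the triphenylphosphine catalyst does not insert into the aryl chloride.

Step 5
Reactants: 8 4,6-dihydroxy-1-benzofuran-3(2H)-one
Product: 9 4,6-bis(benzyloxy)-1-benzofuran-3(2H)-one
Conditions: benzyl bromide (2.2 equiv), K2CO3, DMF, 60 °C
Reagents that add atoms: benzyl bromide, BrCc1ccccc1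
Why: Williamson O-alkylation of both phenols with carbonate in a dipolar aprotic solvent should give the bis(benzyl ether), the weak base disfavouring C2-benzylation.

Step 6
Reactants: 7 5,7-bis(benzyloxy)-8-[2-(benzyloxy)-5-chlorophenyl]-2-(4-methoxyphenyl)-4H-chromen-4-one; 9 4,6-bis(benzyloxy)-1-benzofuran-3(2H)-one
Product: 11 2-Ar*-4,6-bis(benzyloxy)-3-(trimethylsilyloxy)-1-benzofuran, via 2-arylbenzofuranone 10 (not isolated)
Conditions: Pd(OAc)2 (5 mol %), XPhos (10 mol %), K3PO4 (2.5 equiv), toluene, 100 °C, under argon; then Me3SiCl (1.5 equiv), 0 °C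
Reagents that add atoms: chlorotrimethylsilane, C[Si](C)(C)Cl
Why: Palladium-catalysed ketone enolate α-arylation with an aryl chloride (dialkylbiarylphosphine ligand) should stop at mono-arylation because 10 enolises to the aromatic 3-oxidobenzofuran, which is then O-silylated in the same flask to avoid autoxidation.

Step 7
Reactants: 11 2-Ar*-4,6-bis(benzyloxy)-3-(trimethylsilyloxy)-1-benzofuran
Product: 12 (1aR,6bR)-1a-Ar*-4,6-bis(benzyloxy)-6b-(trimethylsilyloxy)-1a,6b-dihydro-1H-cyclopropa[b][1]benzofuran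
Conditions: Et2Zn (2 equiv), CH2I2 (4 equiv), N-Boc-valyl-proline methyl ester (0.25–1.0 equiv, antipode as required), CH2Cl2, −40 to −10 °C
Reagents that add atoms: diiodomethane, ICI
Why: Proposed new method: enantioselective Simmons–Smith methylene transfer to the C2=C3 bond of a benzofuran, which is here a tetrasubstituted, doubly oxygen-donor enol ether of low aromatic stabilisation and so matched to the electrophilic zinc carbenoid; concerted syn addition through the butterfly transition state can only give the cis-fused cyclopropane, and the dipeptide-bound (iodomethyl)zinc species is expected to discriminate the enantiotopic faces, setting C1a and C6b together; the closest known reaction types are the dipeptide-ligated zinc-carbenoid cyclopropanation of aryl-conjugated trimethylsilyl enol ethers and the cyclopropanation of benzofuran 2,3-bonds by metal carbenoids.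

Step 8
Reactants: 12 (1aR,6bR)-1a-Ar*-4,6-bis(benzyloxy)-6b-(trimethylsilyloxy)-1a,6b-dihydro-1H-cyclopropa[b][1]benzofuran
Product: 14 (2S)-2-Ar*-5,7-bis(benzyloxy)-2,3-dihydro-4H-chromen-4-one, via cyclopropanol 13 (not isolated)
Conditions: K2CO3 (0.2 equiv), MeOH/THF (3:1), −20 to 0 °C; then AcOH
Reagents that add atoms: none
Why: Proposed new method: methanolysis of the O–Si bond gives the cyclopropoxide of 13, whose oxygen lone pair pushes into the strained C1a–C6b fusion bond (homoenolate-type heterolysis), so that C6b–O becomes the C4 carbonyl while the developing carbanion at C1a, stabilised by the aryl group and the aryloxy oxygen, is protonated by methanol on the face opposite the breaking bond (SE2, inversion), turning (1aR)-C1a into (2S)-C2. The closest known reaction types are the base-induced ring opening of 2-arylcyclopropanols, which cleaves toward the benzylic carbon with inversion, and the one-carbon ring enlargement of ketones through siloxycyclopropanes. No ring is closed by bond formation: the six-membered pyranone ring is unveiled from the five-membered dihydrofuran ring by scission of the zero-atom bridge of the 2-oxabicyclo[3.1.0]hexane, the cyclopropane CH2 becoming C3. The only new stereocentre, C2, is controlled by the configuration of C1a (substrate control, stereospecific), and C6b is lost as the carbonyl carbon. The step needs internal (C1a–C6b) rather than external (C6b–C1) cleavage, which the benzylic and α-oxygen stabilisation at C1a and the larger strain release should secure, and it needs the flavanone not to reopen by E1cB to the chalcone, which catalytic carbonate, low temperature and an acidic quench should secure.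

Step 9
Reactants: 14 (2S)-2-Ar*-5,7-bis(benzyloxy)-2,3-dihydro-4H-chromen-4-one
Product: 15 2,3-dihydropodocarpusflavone A
Conditions: H2 (1 atm), Pd/C (10 %), EtOAc/MeOH, rt
Reagents that add atoms: none
Why: Catalytic hydrogenolysis should remove the five aryl benzyl ethers under neutral conditions that leave the aryl methyl ether, the pyrone double bond of the flavone and the base-sensitive C2 stereocentre untouched.

**Compound list**

1 | 1-[2,4-bis(benzyloxy)-6-hydroxyphenyl]ethan-1-one | CC(=O)c1c(O)cc(OCc2ccccc2)cc1OCc1ccccc1 | starting material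
2 | 1-[4,6-bis(benzyloxy)-2-hydroxy-3-iodophenyl]ethan-1-one | CC(=O)c1c(O)c(I)c(OCc2ccccc2)cc1OCc1ccccc1 | intermediate
3 | 4-methoxybenzaldehyde | COc1ccc(C=O)cc1 | starting material
4 | (E)-1-[4,6-bis(benzyloxy)-2-hydroxy-3-iodophenyl]-3-(4-methoxyphenyl)prop-2-en-1-one | COc1ccc(/C=C/C(=O)c2c(O)c(I)c(OCc3ccccc3)cc2OCc2ccccc2)cc1 | intermediate
5 | 5,7-bis(benzyloxy)-8-iodo-2-(4-methoxyphenyl)-4H-chromen-4-one | COc1ccc(-c2cc(=O)c3c(OCc4ccccc4)cc(OCc4ccccc4)c(I)c3o2)cc1 | intermediate
6 | [2-(benzyloxy)-5-chlorophenyl]boronic acid | OB(O)c1cc(Cl)ccc1OCc1ccccc1 | starting material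
7 | 5,7-bis(benzyloxy)-8-[2-(benzyloxy)-5-chlorophenyl]-2-(4-methoxyphenyl)-4H-chromen-4-one (Ar*–Cl) | COc1ccc(-c2cc(=O)c3c(OCc4ccccc4)cc(OCc4ccccc4)c(-c4cc(Cl)ccc4OCc4ccccc4)c3o2)cc1 | intermediate
8 | 4,6-dihydroxy-1-benzofuran-3(2H)-one | O=C1COc2cc(O)cc(O)c12 | starting material
9 | 4,6-bis(benzyloxy)-1-benzofuran-3(2H)-one | O=C1COc2cc(OCc3ccccc3)cc(OCc3ccccc3)c12 | intermediate
10 | 2-Ar*-4,6-bis(benzyloxy)-1-benzofuran-3(2H)-one (racemic at C2, present as its potassium enolate) | COc1ccc(-c2cc(=O)c3c(OCc4ccccc4)cc(OCc4ccccc4)c(-c4cc(C5Oc6cc(OCc7ccccc7)cc(OCc7ccccc7)c6C5=O)ccc4OCc4ccccc4)c3o2)cc1 | intermediate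
11 | 2-Ar*-4,6-bis(benzyloxy)-3-(trimethylsilyloxy)-1-benzofuran | COc1ccc(-c2cc(=O)c3c(OCc4ccccc4)cc(OCc4ccccc4)c(-c4cc(-c5oc6cc(OCc7ccccc7)cc(OCc7ccccc7)c6c5O[Si](C)(C)C)ccc4OCc4ccccc4)c3o2)cc1 | intermediate
12 | (1aR,6bR)-1a-Ar*-4,6-bis(benzyloxy)-6b-(trimethylsilyloxy)-1a,6b-dihydro-1H-cyclopropa[b][1]benzofuran | C[Si](C)(C)O[C@@]12C[C@]1(c1ccc(OCc3ccccc3)c(-c3c(OCc4ccccc4)cc(OCc4ccccc4)c4c(=O)cc(-c5ccc(OC)cc5)oc34)c1)Oc1cc(OCc3ccccc3)cc(OCc3ccccc3)c12 | intermediate
13 | (1aR,6bR)-1a-Ar*-4,6-bis(benzyloxy)-1a,6b-dihydro-1H-cyclopropa[b][1]benzofuran-6b-ol | O[C@@]12C[C@]1(c1ccc(OCc3ccccc3)c(-c3c(OCc4ccccc4)cc(OCc4ccccc4)c4c(=O)cc(-c5ccc(OC)cc5)oc34)c1)Oc1cc(OCc3ccccc3)cc(OCc3ccccc3)c12 | intermediate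
14 | (2S)-2-Ar*-5,7-bis(benzyloxy)-2,3-dihydro-4H-chromen-4-one (pentabenzyl ether of the target) | COc1ccc(-c2cc(=O)c3c(OCc4ccccc4)cc(OCc4ccccc4)c(-c4cc([C@@H]5CC(=O)c6c(OCc7ccccc7)cc(OCc7ccccc7)cc6O5)ccc4OCc4ccccc4)c3o2)cc1 | intermediate
15 | 2,3-dihydropodocarpusflavone A, (2S)-5,7-dihydroxy-2-{4-hydroxy-3-[5,7-dihydroxy-2-(4-methoxyphenyl)-4-oxo-4H-chromen-8-yl]phenyl}-2,3-dihydro-4H-chromen-4-one | COc1ccc(-c2cc(=O)c3c(O)cc(O)c(-c4cc([C@@H]5CC(=O)c6c(O)cc(O)cc6O5)ccc4O)c3o2)cc1 | target

**Step count and risks**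

Total steps: 9. Longest linear sequence: 8 (steps 1–4 and 6–9; step 5 is a one-step side branch).

Steps most likely to fail:

1. Step 7. The chiral zinc carbenoid may not discriminate the two enantiotopic faces of the planar benzofuran well enough, or methylene transfer to the tetrasubstituted, partly aromatic C2=C3 bond may be too slow. The fallback leaves the cyclopropane route and sets the stereocentre by a known asymmetric conjugate addition. It sets out from 7 and 1 and comes back at 14. Compound 7 is borylated (B2(OH)4, Pd(OAc)2/XPhos, KOAc, EtOH, 80 °C) to [4-(benzyloxy)-3-{5,7-bis(benzyloxy)-2-(4-methoxyphenyl)-4-oxo-4H-chromen-8-yl}phenyl]boronic acid F1. In parallel, 1 is condensed with N,N-dimethylformamide dimethyl acetal to the enaminone (E)-1-[2,4-bis(benzyloxy)-6-hydroxyphenyl]-3-(dimethylamino)prop-2-en-1-one F2, which closes under acid to 5,7-bis(benzyloxy)-4H-chromen-4-one F3. Palladium-catalysed enantioselective 1,4-addition of F1 to F3 (Pd(OCOCF3)2, the t-BuPyOX antipode that gives 2S, NH4PF6, H2O, ClCH2CH2Cl, 60 °C, no base) should give 14 directly, and the route continues with step 9.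

2. Step 8. The alkoxide may cleave the external C6b–C1 bond instead (leading to a 2-methylbenzofuranone), a free and long-lived benzylic carbanion may erode the configuration, or the product may reopen by E1cB to the chalcone. The fallback builds the flavanone ring classically and resolves it with known chemistry. It sets out from 5 and 1 and comes back at 14. Suzuki–Miyaura coupling of 5 with commercial [2-(benzyloxy)-5-formylphenyl]boronic acid gives 4-(benzyloxy)-3-[5,7-bis(benzyloxy)-2-(4-methoxyphenyl)-4-oxo-4H-chromen-8-yl]benzaldehyde F4. Claisen–Schmidt condensation of F4 with 1 (Ba(OH)2, MeOH) gives the 2′-hydroxychalcone (E)-1-[2,4-bis(benzyloxy)-6-hydroxyphenyl]-3-Ar*-prop-2-en-1-one F5. NaOAc in refluxing EtOH closes it by oxa-Michael addition to racemic 2-Ar*-5,7-bis(benzyloxy)-2,3-dihydro-4H-chromen-4-one F6. Kinetic resolution by asymmetric transfer hydrogenation (the RuCl(p-cymene)(TsDPEN) antipode that reduces the 2R ketone, HCO2H/Et3N, about half conversion) should convert the 2R enantiomer into the cis-flavanol (2R,4R)-2-Ar*-5,7-bis(benzyloxy)-3,4-dihydro-2H-chromen-4-ol F7, which is separated from unreacted 14; 14 then goes on to step 9.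

3. Step 6. Oxidative addition into the electron-rich, bulky aryl chloride may be so slow that base-mediated self-condensation and autoxidation of the benzofuranone enolate take over. The fallback changes the order of bond formation. It sets out from 9 and 5 and comes back at 10, which is silylated to 11 as in step 6. Compound 9 is α-arylated at the C–Br bond of commercial 1-(benzyloxy)-4-bromo-2-chlorobenzene, a small and fast-reacting partner, to give 2-[4-(benzyloxy)-3-chlorophenyl]-4,6-bis(benzyloxy)-1-benzofuran-3(2H)-one F8. Compound 5 is converted by Miyaura borylation (B2pin2, Pd(dppf)Cl2, KOAc, dioxane) into 5,7-bis(benzyloxy)-2-(4-methoxyphenyl)-8-(4,4,5,5-tetramethyl-1,3,2-dioxaborolan-2-yl)-4H-chromen-4-one F9. Suzuki–Miyaura coupling of F8 with F9 (Pd(OAc)2/SPhos, K3PO4, degassed toluene/H2O) should give 10 as its enolate.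

**Further compounds**

F1 | step 7 | [4-(benzyloxy)-3-{5,7-bis(benzyloxy)-2-(4-methoxyphenyl)-4-oxo-4H-chromen-8-yl}phenyl]boronic acid | COc1ccc(-c2cc(=O)c3c(OCc4ccccc4)cc(OCc4ccccc4)c(-c4cc(B(O)O)ccc4OCc4ccccc4)c3o2)cc1
F2 | step 7 | (E)-1-[2,4-bis(benzyloxy)-6-hydroxyphenyl]-3-(dimethylamino)prop-2-en-1-one | CN(C)/C=C/C(=O)c1c(O)cc(OCc2ccccc2)cc1OCc1ccccc1
F3 | step 7 | 5,7-bis(benzyloxy)-4H-chromen-4-one | O=c1ccoc2cc(OCc3ccccc3)cc(OCc3ccccc3)c12
F4 | step 8 | 4-(benzyloxy)-3-[5,7-bis(benzyloxy)-2-(4-methoxyphenyl)-4-oxo-4H-chromen-8-yl]benzaldehyde | COc1ccc(-c2cc(=O)c3c(OCc4ccccc4)cc(OCc4ccccc4)c(-c4cc(C=O)ccc4OCc4ccccc4)c3o2)cc1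
F5 | step 8 | (E)-1-[2,4-bis(benzyloxy)-6-hydroxyphenyl]-3-Ar*-prop-2-en-1-one | COc1ccc(-c2cc(=O)c3c(OCc4ccccc4)cc(OCc4ccccc4)c(-c4cc(/C=C/C(=O)c5c(O)cc(OCc6ccccc6)cc5OCc5ccccc5)ccc4OCc4ccccc4)c3o2)cc1
F6 | step 8 | racemic 2-Ar*-5,7-bis(benzyloxy)-2,3-dihydro-4H-chromen-4-one | COc1ccc(-c2cc(=O)c3c(OCc4ccccc4)cc(OCc4ccccc4)c(-c4cc(C5CC(=O)c6c(OCc7ccccc7)cc(OCc7ccccc7)cc6O5)ccc4OCc4ccccc4)c3o2)cc1
F7 | step 8 | (2R,4R)-2-Ar*-5,7-bis(benzyloxy)-3,4-dihydro-2H-chromen-4-ol | COc1ccc(-c2cc(=O)c3c(OCc4ccccc4)cc(OCc4ccccc4)c(-c4cc([C@H]5C[C@@H](O)c6c(OCc7ccccc7)cc(OCc7ccccc7)cc6O5)ccc4OCc4ccccc4)c3o2)cc1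
F8 | step 6 | 2-[4-(benzyloxy)-3-chlorophenyl]-4,6-bis(benzyloxy)-1-benzofuran-3(2H)-one | O=C1C(c2ccc(OCc3ccccc3)c(Cl)c2)Oc2cc(OCc3ccccc3)cc(OCc3ccccc3)c12
F9 | step 6 | 5,7-bis(benzyloxy)-2-(4-methoxyphenyl)-8-(4,4,5,5-tetramethyl-1,3,2-dioxaborolan-2-yl)-4H-chromen-4-one | COc1ccc(-c2cc(=O)c3c(OCc4ccccc4)cc(OCc4ccccc4)c(B4OC(C)(C)C(C)(C)O4)c3o2)cc1
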